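Remarks on the chemistry, valid for everything below:
- Numbering: C1–C6 are the ring atoms of the target, C7 the methyl on C1, C8=C9 the side chain on C1, C10 the carbon on C3. The same numbers are used for every intermediate.
- Catalyst: the sense in which a chiral primary amino acid selects between the two acetyl groups of 5 cannot be read from a close precedent; whichever enantiomer delivers the drawn configuration at C1 is meant, and a first run settles the choice.

## Analysis of the target

Compound 20 is a monocyclic C10 pentahalide: a cyclohexane with C1 (quaternary, bearing the C7 methyl and the (Z)-C8=C9 chlorovinyl group), C2H2, C3 (bearing Br and the C10H2Br group), C4HCl, C5H2 and C6HCl. It has four stereocentres, C1 (S), C3 (S), C4 (R) and C6 (S), two of them fully substituted. The two secondary chlorines, the tertiary bromine and the chlorovinyl group lie on one face of the ring, and the C7 methyl and the bromomethyl group on the other; in the chair with both chlorines equatorial, methyl and CH2Br are equatorial and the chlorovinyl group and C3–Br are 1,3-diaxial. The sensitive groups are the Z-vinyl chloride (isomerisation, over-reduction), the tertiary bromide beside a primary one (elimination, reductive loss of bromine) and the secondary chlorides (elimination with base); no oxygen or nitrogen remains to protect or to steer reagents. The synthesis is hard because the absolute configuration must be created at an all-carbon quaternary centre, because C6–Cl sits next to that centre and C4–Cl next to the fully substituted C3, and because five halogens of two kinds must go in with site and face control in an order that lets the earlier ones survive. The strategy rests on C1: the ring unit C6–C5 and the side chain C8–C9 are both two-carbon units on it, so both can begin as acetyl groups, which makes C1 a prochiral carbon with two enantiotopic acetyl groups. Closing C4–C5 by an aldol addition of one of them creates C1 and C4 together and leaves a C6 ketone, a C8 acetyl group and a C3=C10 methylene where the C6 chlorine, the chlorovinyl group and the two bromines are needed.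

## Retrosynthetic reasoning

20 to 19. The Z-chloroalkene is taken back to the chloroalkyne 19 by removing two hydrogens from C8 and C9. This is the last forward step because the vinyl chloride is the group most easily isomerised or over-reduced. The alkyne also serves twice before that: it is electron-poor and not attacked during bromination, and it is the slimmest possible axial group on C1 when C3 is attacked. With C3=C10 already saturated in 19, the semireduction has no second π bond to distinguish, which it would have if it came before the bromination.

19 to 18. The C3–Br and C10–Br bonds are cut together, which leads to the C3=C10 methylene of 18. The forward anti addition of two bromine atoms must put the C3 bromine axial, cis to the chloroethynyl group; the chair of 18, fixed by two equatorial chlorines, is the controlling element.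

18 to 16, 15 and 13. Each C–Cl bond is cut to a C–O bond of opposite configuration, so both oxygens must be cis to the C7 methyl. The two substitutions are kept apart because two free hydroxyls in a cis-1,3 relation form cyclic derivatives with dehydrating chlorinating agents and because the two sites differ: C6 is flanked by the quaternary C1, C4 is allylic. C6 is substituted first, on 13 through its triflate 14, while C4 still carries a silyl ether. C4 is substituted last, through 17, because the allylic chloride 18 can isomerise by SN2′ and should be consumed at once.

13 to 9. The C8≡C9–Cl unit is traced to the acetyl group: C9–Cl comes from the acetylide 11 and the triple bond from the enol triflate 10 of the methyl ketone 9; the chloroalkyne 12 formed in this way loses its trimethylsilyl group on the way to 13. C1 is quaternary, so the acetyl group enolises only toward C9. The forward sequence needs a strong amide base, so it must come before any C–Cl bond is present. The C6 oxygen must already be reduced and both oxygens masked: a C6 ketone would compete for the base, and a C6 alkoxide β to the C8 ketone would undergo retro-aldol cleavage.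

9 to 8, 7 and 6. The C6 carbinol comes from the C6 ketone by hydride addition. The forward step must choose the ring ketone over the acetyl group and place the hydroxyl cis to the C4 oxygen. A chelation-controlled reduction of the free ketol 6, the usual route to a syn 1,3-diol in open chains, is not relied on: the chelate would have to bridge the cyclohexanone between the C4 oxygen and the in-plane lone pairs of the C6 carbonyl, and a hydride bound to the C4 oxygen would be delivered to the wrong face. The C4 hydroxyl is therefore silylated first, which gives 7, and the silyl ether is used as a steric shield; the same ether is needed anyway for the base chemistry. A wrong C4 epimer cannot be mended at the ketol stage by oxidation and re-reduction; that correction is moved behind the C6 reduction (see the fallback to step 3).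

6 to 5. This is the key disconnection: C4–C5 is cut, opening the ring to the achiral keto enal 5. Cutting here, and not at C1–C2 or C3–C4, is what turns the quaternary centre into a prochiral one, so a catalyst can create C1 and C4 in the ring-forming step. The aldehyde of 5 has no α-hydrogen and cannot form an enamine or enolate of its own; the only nucleophilic positions are the two acetyl methyl groups. The forward reaction must pick one acetyl group, one aldehyde face, and 1,2- over 1,4-addition.

5 to 3, 4, 1 and 2. C3=C10 is cut to the aldehyde 3 and formaldehyde 4 (α-methylenation), and C1–C2 to 3-methylpentane-2,4-dione 1 and acrolein 2 (Michael addition). Both are standard reactions on commodity chemicals and create no stereocentre, so the precursor is reached in two steps and the risk of the route sits in the key step.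

## Alternatives that were turned down

Alternative 1: No ring bond is made. The prochiral 4-methyl-4-[(tert-butyldiphenylsilyloxy)methyl]cyclohexa-2,5-dien-1-one A1 is desymmetrised by nucleophilic epoxidation of one of its two enantiotopic enone arms under iminium catalysis with a chiral primary-amine salt and a peroxide. This gives the epoxy enone A2 with the oxirane cis to the C7 methyl, fixing C1 and the C6 oxygen together. In its favour: amine-catalysed epoxidation of cyclic enones is better precedented than the aldol chosen here, the two arms of the rigid dienone A1 are cleanly differentiated, and there is no 1,2/1,4 ambiguity. On precedent and on likely enantiocontrol it is the stronger plan. Against it for this target: A2 holds only eight of the ten carbons. C10 must be added at C3, which is one of two α-positions of the C4 ketone, and C9 must be added by chloromethylenation of a neopentyl aldehyde, with poor Z control. The C5 oxygen must also be removed again, the C2=C3 bond reduced, and the C4 ketone turned into a chloride with its own stereocontrol. The chosen route offers instead the complete carbon skeleton, with C3=C10, the C6 ketone and the C8–C9 acetyl group in place, directly after the key step.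

Alternative 2: The C3–C4 bond is cut. The ynal 3-(tert-butyldimethylsilyloxy)-4-[(4-methoxybenzyloxy)methyl]-4-methylhept-6-ynal A3 is cyclised by Ni(cod)2, a zerovalent nickel complex, with a phosphine and Et3SiH through an oxanickelacycle to the silyl ether A4, which has the exocyclic C3=C10 methylene beside the C4 oxygen. In its favour: this reductive alkyne–aldehyde coupling delivers exactly the methylene-carbinol motif, six-membered closures of this type are known, no conjugate pathway competes, and the two oxygens emerge differently protected, which suits two separate chlorinations better than the chosen route does at that stage. Against it: the key step makes one bond and one stereocentre (C4) under substrate control, while the quaternary C1 and the C6 carbinol must already be present in the acyclic precursor A3, which needs its own asymmetric synthesis. Terminal alkynes are also the less well-behaved partners in this coupling, and A4 still lacks C9, so the oxymethyl group must be unmasked, oxidised and homologated. The chosen route offers instead a precursor made in two steps, catalytic creation of the quaternary centre, and the C8–C9 unit from the start.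

Alternative 3: C4–C5 and C5–C6 are both cut, and the one-carbon piece C5 is nitromethane A7. The dialdehyde 2-[(tert-butyldimethylsilyloxy)methyl]-3-(2-formyl-1,3-dioxolan-2-yl)-2-methylpropanal A5 takes up the nitronate of A7 at its C4 aldehyde and, after a second deprotonation, at its C6 aldehyde, which gives the all-equatorial nitro diol A6. In its favour: two C–C bonds and three stereocentres form in one operation under thermodynamic control, and both hydroxyls come out cis to the C7 methyl as double inversion requires; per step it builds more than the chosen aldol. Against it: C5 of the target is a methylene, so the nitro group of A6 must be removed by radical denitration from a β,β′-dihydroxy nitro compound that is prone to retro-Henry cleavage. A5 must already carry C1 as a resolved quaternary stereocentre, so the key step creates no absolute configuration. The C3 ketal must later be methylenated and the oxymethyl group homologated to the chlorovinyl group. The chosen route offers instead absolute stereochemistry created in the ring-forming step, no atom that must be removed later, and fewer functional-group changes.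

Key step: step 3

## Route

Step 1
Reactants: 1 3-methylpentane-2,4-dione; 2 acrolein
Product: 3 4-acetyl-4-methyl-5-oxohexanal
Conditions: Et3N (5 mol %), MeCN, 0 °C → rt
Reagents that add atoms: none
Why: Michael addition of the doubly stabilised enolate of 1 to the enal forms C1–C2 and the quaternary carbon. With catalytic amine at or below room temperature neither retro-Claisen cleavage of the β-diketone nor aldol closure is expected, and C1 is not a stereocentre because its two acetyl groups are identical.

Step 2
Reactants: 3 4-acetyl-4-methyl-5-oxohexanal; 4 formaldehyde (37 % aqueous)
Product: 5 4-acetyl-4-methyl-2-methylidene-5-oxohexanal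
Conditions: pyrrolidine (10 mol %), EtCO2H (10 mol %), i-PrOH, 45 °C
Reagents that add atoms: none
Why: Amine-catalysed Mannich condensation with formaldehyde and loss of the amine (α-methylenation of an aldehyde) installs C10 as the C3=C10 methylene. The hindered acetyl groups should not condense with pyrrolidine under these conditions; the product is used at once because α-substituted acroleins dimerise on standing.

Step 3
Reactants: 5 4-acetyl-4-methyl-2-methylidene-5-oxohexanal
Product: 6 (2S,5S)-2-acetyl-5-hydroxy-2-methyl-4-methylidenecyclohexan-1-one (C4–OH cis to the C7 methyl)
Conditions: O-tert-butylthreonine (20 mol %) of the enantiomeric series that gives 6, DMF, 0 °C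
Reagents that add atoms: none
Why: Proposed new method: the primary amino group of the catalyst condenses with one acetyl group of 5 to an N–H enamine on its methyl side (C1 is quaternary, and the aldehyde, having no α-hydrogen, can form no enamine), the carboxylic acid hydrogen-bonds the C4 carbonyl oxygen, and the enamine carbon C5 adds to C4; hydrolysis of the iminium ion at C6 releases 6 and the catalyst. The closest known reaction type is the amino-acid-catalysed enantiogroup-differentiating intramolecular aldol (Hajos–Parrish cyclisation), in which the two enantiotopic carbonyl groups are the acceptors, whereas here they are the donors and the acceptor is an enal; a primary amine is used because secondary amines hardly form enamines of tert-alkyl methyl ketones. The ring C1–C6 closes in the 6-(enolendo)-exo-trig mode through a chair-like transition state. C1 is set by the catalyst: its acid group sits on one face of the enamine and draws the tethered aldehyde to that face, and the two acetyl groups differ in which of the remaining C1 substituents, methyl or acetyl, must then sit beside the enamine nitrogen. C4 is set in the same transition state relative to C1; the arrangement in which the acid group reaches the carbonyl oxygen while the second acetyl group stays clear of the enamine nitrogen is expected to leave the hydroxyl cis to the C7 methyl, and this is the less secure of the two selectivities. The step needs 1,2-addition at C4 and not 6-endo conjugate addition of C5 to C10; the substrate supplies the single enolisable site of each acetyl group and the non-enolisable aldehyde, while the 1,2-preference rests on acid activation of the carbonyl oxygen and low temperature and is not enforced by the substrate. The aldehyde also condenses reversibly with the catalyst to an α-methylene imine, an off-cycle state that is the origin of the conjugate-addition risk.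

Step 4
Reactants: 6 (2S,5S)-2-acetyl-5-hydroxy-2-methyl-4-methylidenecyclohexan-1-one
Product: 7 2-acetyl-5-(tert-butyldimethylsilyloxy)-2-methyl-4-methylidenecyclohexan-1-one (C4–OSi cis to the C7 methyl)
Conditions: TBSOTf, 2,6-lutidine, CH2Cl2, −78 °C
Reagents that add atoms: tert-butyldimethylsilyl trifluoromethanesulfonate, CC(C)(C)[Si](C)(C)OS(=O)(=O)C(F)(F)F
Why: Silylation of the unhindered allylic hydroxyl with a silyl triflate and a hindered pyridine base at low temperature avoids β-elimination of the ketol. The bulky ether shields the methyl-bearing face of C6 for step 5 and withstands the strong base of step 7.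

Step 5
Reactants: 7 2-acetyl-5-(tert-butyldimethylsilyloxy)-2-methyl-4-methylidenecyclohexan-1-one
Product: 8 1-[4-(tert-butyldimethylsilyloxy)-2-hydroxy-1-methyl-5-methylidenecyclohexyl]ethan-1-one (C6–OH and C4–OSi both cis to the C7 methyl)
Conditions: NaBH4 (0.5 equiv), MeOH/CH2Cl2, −78 → −40 °C
Reagents that add atoms: none
Why: Borohydride reduction with a limited amount of hydride; the cyclohexanone carbonyl is more reactive than the tert-alkyl methyl ketone of the acetyl group. Hydride should approach C6 from the face opposite the C7 methyl and the C4 silyloxy group (axial attack anti to the axial methyl in one chair, attack away from the axial silyloxy group in the other), so the new hydroxyl is cis to both.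

Step 6
Reactants: 8 1-[4-(tert-butyldimethylsilyloxy)-2-hydroxy-1-methyl-5-methylidenecyclohexyl]ethan-1-one
Product: 9 1-[4-(tert-butyldimethylsilyloxy)-1-methyl-5-methylidene-2-(trimethylsilyloxy)cyclohexyl]ethan-1-one
Conditions: TMSCl, imidazole, CH2Cl2, 0 °C
Reagents that add atoms: chlorotrimethylsilane, C[Si](C)(C)Cl
Why: Silylation masks the only acidic hydrogen and prevents retro-aldol cleavage of a C6 alkoxide β to the C8 ketone under the amide base of step 7. The trimethylsilyl ether is chosen so that dilute acid removes it while the C4 tert-butyldimethylsilyl ether stays.

Step 7
Reactants: 9 1-[4-(tert-butyldimethylsilyloxy)-1-methyl-5-methylidene-2-(trimethylsilyloxy)cyclohexyl]ethan-1-one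
Product: 13 5-(tert-butyldimethylsilyloxy)-2-(chloroethynyl)-2-methyl-4-methylidenecyclohexan-1-ol (C6–OH cis to the C7 methyl), via enol triflate 10 (not isolated), via lithium acetylide 11 (not isolated), via chloroalkyne trimethylsilyl ether 12 (not isolated)
Conditions: LiN(i-Pr)2 (1.1 equiv), THF, −78 °C; PhNTf2, −78 → 0 °C; LiN(i-Pr)2 (2.5 equiv), −78 °C; NCS, −78 → 0 °C; work-up 1 M HCl/THF, 0 °C
Reagents that add atoms: N-chlorosuccinimide, O=C1CCC(=O)N1Cl
Why: Deprotonation of the acetyl methyl group (the only enolisable position) and O-triflation give the 2-triflyloxy-1-alkene, β-elimination with excess amide base gives the alkyne as its lithium acetylide, and electrophilic chlorination of the acetylide gives the 1-chloroalkyne (ketone-to-alkyne conversion via the enol triflate, then acetylide halogenation). Brief dilute acid in the work-up cleaves only the trimethylsilyl ether; no stereocentre is touched.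

Step 8
Reactants: 13 5-(tert-butyldimethylsilyloxy)-2-(chloroethynyl)-2-methyl-4-methylidenecyclohexan-1-ol
Product: 15 tert-butyl{[5-chloro-4-(chloroethynyl)-4-methyl-2-methylidenecyclohexyl]oxy}dimethylsilane (C6–Cl trans to the C7 methyl), via C6 triflate 14 (not isolated)
Conditions: Tf2O, pyridine, CH2Cl2, −40 °C; then Bu4NCl, −40 → 0 °C
Reagents that add atoms: tetrabutylammonium chloride, CCCC[N+](CCCC)(CCCC)CCCC.[Cl-]
Why: Triflation and SN2 displacement by chloride with inversion put chlorine on the face opposite the C7 methyl. In the favoured chair both oxygens are equatorial, so chloride enters along the axial direction past the axial hydrogens on C2 and C4 while the C7 methyl points to the other face, and the equatorial triflate has no antiperiplanar hydrogen for E2. The displacement is run at this stage because the second C1 substituent is a linear alkyne and no allylic chloride is yet present.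

Step 9
Reactants: 15 tert-butyl{[5-chloro-4-(chloroethynyl)-4-methyl-2-methylidenecyclohexyl]oxy}dimethylsilane
Product: 16 5-chloro-4-(chloroethynyl)-4-methyl-2-methylidenecyclohexan-1-ol (C4–OH cis and C6–Cl trans to the C7 methyl)
Conditions: HF·pyridine, pyridine, THF, 0 °C → rt
Reagents that add atoms: none
Why: Fluoride cleavage of the silyl ether under buffered, weakly acidic conditions frees the allylic C4 hydroxyl without exposing the secondary chloride or the chloroalkyne to base.

Step 10
Reactants: 16 5-chloro-4-(chloroethynyl)-4-methyl-2-methylidenecyclohexan-1-ol
Product: 18 1,5-dichloro-2-(chloroethynyl)-2-methyl-4-methylidenecyclohexane (both chlorines trans to the C7 methyl), via alkoxyphosphonium chloride 17 (not isolated)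
Conditions: Ph3PCl2, imidazole, CH2Cl2, −20 → 0 °C
Reagents that add atoms: dichlorotriphenylphosphorane, ClP(Cl)(c1ccccc1)(c1ccccc1)c1ccccc1
Why: Appel-type deoxychlorination of the secondary allylic alcohol through its alkoxyphosphonium chloride with SN2 inversion; the preformed chlorophosphorane is used so that no free phosphine meets the chloroalkyne. Collapse of the ion pair at C4 in the cold is expected to outrun SN2′ attack at C10, and the allylic chloride is brominated without storage.

Step 11
Reactants: 18 1,5-dichloro-2-(chloroethynyl)-2-methyl-4-methylidenecyclohexane
Product: 19 1-bromo-1-(bromomethyl)-2,4-dichloro-5-(chloroethynyl)-5-methylcyclohexane (C3–Br and both chlorines cis to the chloroethynyl group; CH2Br cis to the C7 methyl)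
Conditions: Br2 (1.0 equiv), CH2Cl2, −78 °C, dark
Reagents that add atoms: bromine, BrBr
Why: Electrophilic anti addition of bromine to the 1,1-disubstituted C3=C10 alkene; the electron-poor chloroalkyne is left alone. With both chlorines equatorial the chair is fixed with the slim chloroethynyl group axial; the bromonium ion should form on the open equatorial side and be opened by bromide at the tertiary carbon C3 along the axial direction, giving axial C3–Br and equatorial CH2Br.

Step 12
Reactants: 19 1-bromo-1-(bromomethyl)-2,4-dichloro-5-(chloroethynyl)-5-methylcyclohexane
Product: 20 (1S,2R,4S,5S)-1-bromo-1-(bromomethyl)-2,4-dichloro-5-[(Z)-2-chloroethenyl]-5-methylcyclohexane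
Conditions: KO2CN=NCO2K, AcOH, MeOH/1,4-dioxane, 0 °C → rt
Reagents that add atoms: none
Why: Concerted syn transfer of two hydrogens from diimide to the chloroalkyne (cis-semireduction of a 1-haloalkyne) gives the Z-chloroalkene. No other multiple bond is left, and C–Cl and C–Br bonds are inert to diimide under these weakly acidic, base-free conditions.

## Compound list

1 | 3-methylpentane-2,4-dione | CC(=O)C(C)C(C)=O | starting material
2 | acrolein (prop-2-enal) | C=CC=O | starting material
3 | 4-acetyl-4-methyl-5-oxohexanal | CC(=O)C(C)(CCC=O)C(C)=O | intermediate
4 | formaldehyde | C=O | starting material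
5 | 4-acetyl-4-methyl-2-methylidene-5-oxohexanal | CC(=O)C(C)(CC(=C)C=O)C(C)=O | intermediate
6 | (2S,5S)-2-acetyl-5-hydroxy-2-methyl-4-methylidenecyclohexan-1-one, C4–OH cis to the C7 methyl | C[C@@]1(C(C)=O)CC(=C)[C@@H](O)CC1=O | intermediate
7 | 2-acetyl-5-(tert-butyldimethylsilyloxy)-2-methyl-4-methylidenecyclohexan-1-one, C4–OSi cis to the C7 methyl | C[C@@]1(C(C)=O)CC(=C)[C@@H](O[Si](C)(C)C(C)(C)C)CC1=O | intermediate
8 | 1-[4-(tert-butyldimethylsilyloxy)-2-hydroxy-1-methyl-5-methylidenecyclohexyl]ethan-1-one, both oxygens cis to the C7 methyl | C[C@@]1(C(C)=O)CC(=C)[C@@H](O[Si](C)(C)C(C)(C)C)C[C@H]1O | intermediate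
9 | 1-[4-(tert-butyldimethylsilyloxy)-1-methyl-5-methylidene-2-(trimethylsilyloxy)cyclohexyl]ethan-1-one | C[C@@]1(C(C)=O)CC(=C)[C@@H](O[Si](C)(C)C(C)(C)C)C[C@H]1O[Si](C)(C)C | intermediate
10 | enol triflate of 9: 1-[4-(tert-butyldimethylsilyloxy)-1-methyl-5-methylidene-2-(trimethylsilyloxy)cyclohexyl]ethenyl trifluoromethanesulfonate | C[C@@]1(C(=C)OS(=O)(=O)C(F)(F)F)CC(=C)[C@@H](O[Si](C)(C)C(C)(C)C)C[C@H]1O[Si](C)(C)C | intermediate (not isolated)
11 | lithium acetylide: the C8≡C9–Li compound with C4–OTBS and C6–OTMS | C[C@@]1(C#C[Li])CC(=C)[C@@H](O[Si](C)(C)C(C)(C)C)C[C@H]1O[Si](C)(C)C | intermediate (not isolated)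
12 | chloroalkyne trimethylsilyl ether: the C8≡C9–Cl compound with C4–OTBS and C6–OTMS | C[C@@]1(C#CCl)CC(=C)[C@@H](O[Si](C)(C)C(C)(C)C)C[C@H]1O[Si](C)(C)C | intermediate (not isolated)
13 | 5-(tert-butyldimethylsilyloxy)-2-(chloroethynyl)-2-methyl-4-methylidenecyclohexan-1-ol, both oxygens cis to the C7 methyl | C[C@@]1(C#CCl)CC(=C)[C@@H](O[Si](C)(C)C(C)(C)C)C[C@H]1O | intermediate
14 | C6 trifluoromethanesulfonate of 13 | C[C@@]1(C#CCl)CC(=C)[C@@H](O[Si](C)(C)C(C)(C)C)C[C@H]1OS(=O)(=O)C(F)(F)F | intermediate (not isolated)
15 | tert-butyl{[5-chloro-4-(chloroethynyl)-4-methyl-2-methylidenecyclohexyl]oxy}dimethylsilane, C6–Cl trans and C4–OSi cis to the C7 methyl | C[C@@]1(C#CCl)CC(=C)[C@@H](O[Si](C)(C)C(C)(C)C)C[C@@H]1Cl | intermediate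
16 | 5-chloro-4-(chloroethynyl)-4-methyl-2-methylidenecyclohexan-1-ol, C4–OH cis and C6–Cl trans to the C7 methyl | C[C@@]1(C#CCl)CC(=C)[C@@H](O)C[C@@H]1Cl | intermediate
17 | alkoxytriphenylphosphonium chloride of 16 (P–O bond at C4) | C[C@@]1(C#CCl)CC(=C)[C@@H](O[P+](c2ccccc2)(c2ccccc2)c2ccccc2)C[C@@H]1Cl.[Cl-] | intermediate (not isolated)
18 | 1,5-dichloro-2-(chloroethynyl)-2-methyl-4-methylidenecyclohexane, both chlorines trans to the C7 methyl | C[C@@]1(C#CCl)CC(=C)[C@H](Cl)C[C@@H]1Cl | intermediate
19 | 1-bromo-1-(bromomethyl)-2,4-dichloro-5-(chloroethynyl)-5-methylcyclohexane, C3–Br and both chlorines cis to the chloroethynyl group | C[C@@]1(C#CCl)C[C@@](Br)(CBr)[C@H](Cl)C[C@@H]1Cl | intermediate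
20 | (1S,2R,4S,5S)-1-bromo-1-(bromomethyl)-2,4-dichloro-5-[(Z)-2-chloroethenyl]-5-methylcyclohexane | C[C@@]1(/C=C\Cl)C[C@@](Br)(CBr)[C@H](Cl)C[C@@H]1Cl | target

## Step count and least certain steps

Total step count: 12. Longest linear sequence: 12 steps (the route is fully linear from 1 and 2).

Step 3 (key step, proposed new method). The catalyst may be held by reversible condensation with the far more reactive aldehyde while enamine formation at the hindered acetyl groups is slow. The resulting α-methylene iminium may lead to 6-endo conjugate closure of C5 onto C10 or to aza-Michael addition of the catalyst. The two acetyl groups may be poorly distinguished, the ring may close to the C4 epimer, or the ketol may dehydrate.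
- Fallback on known reactions only, from 5 back to 6: the ring is closed without any amine by soft enolisation (Bu2BOTf, i-Pr2NEt, CH2Cl2, −78 °C). A boron enolate of a methyl ketone adds to an enal at the carbonyl carbon only, which gives the racemic ketol F1. Kinetic resolution by lipase-catalysed acetylation (Candida antarctica lipase B, vinyl acetate, t-BuOMe) then removes the unwanted enantiomer as its acetate F2 and leaves 6; by the usual empirical rule for lipases, with the methylidene-bearing side taken as the larger group, the (5R) alcohol is expected to be the fast-reacting one.
- If either closure gives the C4-epimeric ketol F3, it is not corrected at once, because oxidation of a ketol of this type would give an enolised cyclohexane-1,3-dione with no bias between C4 and C6. Instead Me4NBH(OAc)3 reduces C6 by hydride delivery from the C4 oxygen to the anti diol F4 with C6 already correct, MnO2 oxidises only the allylic C4 hydroxyl to the hydroxy enone F5, NaBH4–CeCl3 reduces it from the face opposite the C6 hydroxyl to the cis diol F6, and selective silylation of the unhindered allylic hydroxyl (TBSCl, imidazole) rejoins the route at 8.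

Step 8 (chloride displacement at C6). Backside approach is slowed by the quaternary C1, so elimination toward C5 or a 1,2-shift after ionisation of the triflate may overtake substitution.
- Fallback from 13 to 15, breaking the C–O bond homolytically: methyl chlorooxalate (Et3N, DMAP) gives the methyl oxalate F7 and CsOH the cesium oxalate F8. Visible-light photoredox oxidation (Ir[dF(CF3)ppy]2(dtbbpy)PF6, blue light) in the presence of ethyl trichloroacetate releases two CO2 and the C6 radical. The radical should take a chlorine atom on the face away from the C7 methyl and the C4 silyloxy group, giving 15 with no backside approach.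

Step 10 (allylic chlorination at C4). Allylic transposition (SN2′ at C10, giving a primary chloride and a C3=C4 bond) and partial loss of configuration by ion-pair return are possible, because in the favoured chair of 16 the C4–O bond is axial and aligned with the π system.
- Fallback from 13 to 18, with the order of the two substitutions reversed so that C4 reacts while its C–O bond is equatorial: HF·pyridine gives the diol F9. Its favoured chair has both hydroxyls equatorial and the C4–O bond in the nodal plane of the C3=C10 π bond, which switches off the overlap SN2′ needs. NCS–Me2S, which chlorinates allylic alcohols through the alkoxysulfonium salt and leaves hindered saturated alcohols alone, gives the chloro alcohol F10 with inversion. Triflation gives the triflate F11, and Bu4NCl as in step 8 gives 18. The price is that the C6 displacement then runs with the allylic chloride present and must be kept cold and short.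

Step 11 (bromine addition). Facial selectivity at C3 may be poor: equatorial entry of bromide, or opening of the bromonium ion at C10, each gives the C3 epimer. Axial entry is syn to the axial chloroethynyl group, and the C4 chlorine weakens the preference for opening at C3.
- Fallback from 18 through the mixture to 19, using thermodynamic instead of kinetic control: the C3 epimer F12 is not separated but equilibrated. Vicinal dibromides with a tertiary C–Br bond interconvert through the bromonium–bromide ion pair, and return of bromide to C10 inverts C3. Warming with a catalytic soluble bromide (Bu4NBr, MeCN, 60 °C) should drain the epimer into 19, which keeps the larger CH2Br group equatorial and only bromine axial beside the chloroethynyl group.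

Step 5 (ketone reduction). Site selectivity (reduction of the acetyl carbonyl or of both ketones) and facial selectivity at C6 may be insufficient, since the two chairs of 7 are close in energy and the rate difference between the two ketones is modest.
- Fallback from 7 to 8 under catalyst control instead of substrate control: screening of isolated NADPH-dependent ketoreductases with glucose/glucose dehydrogenase recycling, which routinely distinguish both the carbonyl groups and the faces of 2,2-disubstituted 1,3-diketones. This fallback makes no new compound and is entered as F0.

## Further compounds

F1 | step 3 | racemic 2-acetyl-5-hydroxy-2-methyl-4-methylidenecyclohexan-1-one (6 and its enantiomer) | C[C@@]1(C(C)=O)CC(=C)[C@@H](O)CC1=O.C[C@]1(C(C)=O)CC(=C)[C@H](O)CC1=O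
F2 | step 3 | (2R,5R)-2-acetyl-5-acetoxy-2-methyl-4-methylidenecyclohexan-1-one (acetate of the enantiomer of 6) | C[C@]1(C(C)=O)CC(=C)[C@H](OC(C)=O)CC1=O
F3 | step 3 | C4 epimer of 6, hydroxyl trans to the C7 methyl | C[C@@]1(C(C)=O)CC(=C)[C@H](O)CC1=O
F4 | step 3 | anti diol: 1-(2,4-dihydroxy-1-methyl-5-methylidenecyclohexyl)ethan-1-one, C6–OH cis and C4–OH trans to the C7 methyl | C[C@@]1(C(C)=O)CC(=C)[C@H](O)C[C@H]1O
F5 | step 3 | hydroxy enone: 4-acetyl-5-hydroxy-4-methyl-2-methylidenecyclohexan-1-one, C6–OH cis to the C7 methyl | C[C@@]1(C(C)=O)CC(=C)C(=O)C[C@H]1O
F6 | step 3 | cis diol: 1-(2,4-dihydroxy-1-methyl-5-methylidenecyclohexyl)ethan-1-one, both hydroxyls cis to the C7 methyl | C[C@@]1(C(C)=O)CC(=C)[C@@H](O)C[C@H]1O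
F7 | step 8 | methyl oxalate of 13 (mixed oxalate at the C6 oxygen) | C[C@@]1(C#CCl)CC(=C)[C@@H](O[Si](C)(C)C(C)(C)C)C[C@H]1OC(=O)C(=O)OC
F8 | step 8 | cesium oxalate of 13 | C[C@@]1(C#CCl)CC(=C)[C@@H](O[Si](C)(C)C(C)(C)C)C[C@H]1OC(=O)C(=O)[O-].[Cs+]
F9 | step 10 | 4-(chloroethynyl)-4-methyl-6-methylidenecyclohexane-1,3-diol, both hydroxyls cis to the C7 methyl | C[C@@]1(C#CCl)CC(=C)[C@@H](O)C[C@H]1O
F10 | step 10 | 5-chloro-2-(chloroethynyl)-2-methyl-4-methylidenecyclohexan-1-ol, C4–Cl trans and C6–OH cis to the C7 methyl | C[C@@]1(C#CCl)CC(=C)[C@H](Cl)C[C@H]1O
F11 | step 10 | C6 trifluoromethanesulfonate of F10 | C[C@@]1(C#CCl)CC(=C)[C@H](Cl)C[C@H]1OS(=O)(=O)C(F)(F)F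
F12 | step 11 | C3 epimer of 19, C3–Br cis to the C7 methyl | C[C@@]1(C#CCl)C[C@](Br)(CBr)[C@H](Cl)C[C@@H]1Cl
F0 | step 5 | none | none
A1 | alternative 1 | 4-methyl-4-[(tert-butyldiphenylsilyloxy)methyl]cyclohexa-2,5-dien-1-one | CC1(CO[Si](c2ccccc2)(c2ccccc2)C(C)(C)C)C=CC(=O)C=C1
A2 | alternative 1 | 5,6-epoxy-4-methyl-4-[(tert-butyldiphenylsilyloxy)methyl]cyclohex-2-en-1-one, oxirane cis to the methyl | C[C@@]1(CO[Si](c2ccccc2)(c2ccccc2)C(C)(C)C)C=CC(=O)[C@H]2O[C@@H]12
A3 | alternative 2 | 3-(tert-butyldimethylsilyloxy)-4-[(4-methoxybenzyloxy)methyl]-4-methylhept-6-ynal | C[C@@]([C@H](O[Si](C)(C)C(C)(C)C)CC=O)(COCc1ccc(OC)cc1)CC#C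
A4 | alternative 2 | 1-[(4-methoxybenzyloxy)methyl]-1-methyl-3-methylidenecyclohexane with C4 triethylsilyloxy and C6 tert-butyldimethylsilyloxy groups both cis to the methyl | C[C@@]1(COCc2ccc(OC)cc2)CC(=C)[C@@H](O[Si](CC)(CC)CC)C[C@H]1O[Si](C)(C)C(C)(C)C
A5 | alternative 3 | 2-[(tert-butyldimethylsilyloxy)methyl]-3-(2-formyl-1,3-dioxolan-2-yl)-2-methylpropanal | C[C@@](C=O)(CO[Si](C)(C)C(C)(C)C)CC1(OCCO1)C=O
A6 | alternative 3 | all-equatorial 5-nitro-4,6-diol with C3 dioxolane and C1 silyloxymethyl, both hydroxyls cis to the methyl | C[C@@]1(CO[Si](C)(C)C(C)(C)C)CC2(OCCO2)[C@@H](O)[C@H]([N+](=O)[O-])[C@H]1O
A7 | alternative 3 | nitromethane | C[N+](=O)[O-]
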